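The earlier runs and the new flask are calculated for substances that don't exist.

The substrate disappeared faster in the beta run at 85 °C than in the gamma run at 58 °C: 0.106 min⁻¹ against 0.00932 min⁻¹, read as first-order constants from the last reading of each run.

| flask | substrate | catalyst | temperature | remark | time |
|---|---|---|---|---|---|
| gamma | 0.80 M | 0.13 mol% | 58 °C | run made earlier |  |
| beta | 0.80 M | 0.3 mol% | 85 °C | run made earlier |  |
| delta | 1.6 M | 0.2 mol% | 58 °C | run made earlier |  |
| amber | 0.80 M | 0.2 mol% | 70 °C |  | 12 min |
| ochre | 0.80 M | 0.2 mol% | 45 °C |  | 12 min |
| teal | 0.80 M | 0.2 mol% | 95 °C |  | 12 min |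

- gamma (time / min: intermediate / %, target / %, substrate / %): 5.00: 3, 2, 96; 10.0: 5, 1, 90; 15.0: 10, 2, 90; 20.0: 14, 1, 83
- beta (time / min: intermediate / %, target / %, substrate / %): 0.500: 6, 3, 93; 1.33: 11, 4, 84; 3.00: 19, 8, 72; 4.00: 21, 13, 64; 6.00: 21, 24, 53
- delta (time / min: intermediate / %, target / %, substrate / %): 5.00: 2, 1, 95; 10.0: 6, 5, 91; 15.0: 8, 5, 88; 20.0: 7, 5, 84

(readings scatter by 1.5 percentage points)

- the numbers in the tables scatter with a standard deviation of 1.5 percentage points
- what may be going on: substrate -> intermediate; catalyst + intermediate -> catalyst + target; substrate -> decomposition product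

- which flask leads in amount of intermediate, in percent of the substrate charged ("all alike" within 1.5 percentage points) (amber / ochre / teal / all alike)
- how much intermediate is there at the end, in percent of the substrate charged: amber
- how much intermediate is there at the end, in percent of the substrate charged: ochre
- how much intermediate is there at the end, in percent of the substrate charged: teal

I froze the catalyst. The proposed scheme hands it back after each turn, so at a fixed loading the intermediate drains by a pseudo-first-order step, while the substrate feeds it at the constant above. The last beta reading sums to 98.0% of the charge, so I dropped the decomposition product.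

I scaled the drain to 0.2 mol% on 0.80 M. The climb of the target in beta gave 0.169 min⁻¹. The target in delta, over the area under its intermediate, gave 0.0256 min⁻¹. Both are readings with their scatter, and I took the logarithms of feed and drain as straight in temperature.

For teal that made the feed 0.260 min⁻¹ and the drain 0.341 min⁻¹. Its curve starts with the feed as slope and bends over at the peak time, the logarithm of drain over feed divided by drain minus feed: 3.35 min. The top of teal stands near 31.9% of the charge. By 12 min teal has come down to 8.82%, on its way toward zero.

Amber, with feed 0.0274 min⁻¹ and drain 0.0593 min⁻¹, peaks at 24.2 min, so it is still climbing at 19.7%. Ochre, with feed 0.00289 min⁻¹ and drain 0.0103 min⁻¹, stands at 3.21%. I chose amber.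

The forecast named amber, with 19% for amber, 2.5% for ochre and 9% for teal, calling teal “already past its maximum”. My ochre stood higher.

Amber led with 18.6%, against 2.45% in ochre and 8.34% in teal.

    substrate → intermediate (k = 0.0268 min⁻¹, Ea = 91.0 kJ mol⁻¹)
    catalyst + intermediate → catalyst + target (k = 41.3 M⁻¹ min⁻¹, Ea = 72.0 kJ mol⁻¹)
    substrate → decomposition product (k = 1.56 × 10⁻⁴ min⁻¹, Ea = 110 kJ mol⁻¹)
    (constants at 70 °C)

In teal the intermediate was made 1.20 times as fast as it was used at 2.70 min, and 0.451 times at 12.0 min. The peak time of 3.35 min falls between those two moments.

For a flask like teal kept at 80 °C, feed 0.0675 min⁻¹ and drain 0.119 min⁻¹ put the peak at 11.0 min, close to the reading at 12 min, with a top near 27.0%. That flask gives 24.3% at 12.0 min.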